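**Plan**
- Retrosynthesis: first cleave the tert-butyl ester and trace the C7-OAc/C8-OH pair back through a 7β,8β-epoxy-14-ketone to the C7=C8 enone. Then return the C13 vinyl group and O11 to a bridging γ-lactone, the CH2CO2H arm to a C1 aldehyde and CMe2 to CH2. Last, cut both ring-B bonds C9–C10 and C5–C6 together ([4+2]) into the ring-C vinyl diene 11 and the enal 13.
- Forward: ring C is made first (catalytic asymmetric Diels–Alder, iodolactonisation, vinylation). Ring B then closes in one intermolecular Diels–Alder step that joins a ten-carbon and a six-carbon fragment at the quaternary carbon C10. Side arms and the oxygen pattern follow.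
- Enabling feature: ring B (C5–C10) carries oxygen on C7 and C8, the mark of a C7=C8 cyclohexene. On ring C, O11 and the vinyl carbon C15 on C13 are 1,3-cis, so they can be tied as a γ-lactone (6-oxabicyclo[3.2.1]octene) that covers the α-face of the diene C9=C8–C7=C6.
- Stereochemistry: C13 from the enantioselective Diels–Alder step; C11 from iodolactonisation; C9, C10 and C5 from the key step (β-face, exo, E-alkene); C8 and C7 from a 14β-OH-directed epoxidation and trans-diaxial acetolysis.

Key step: step 11

Remarks (chemistry):
- Numbering is the usual diterpene numbering of the target. Ring B = C5, C6, C7, C8, C9, C10; ring C = C8, C9, C11, C12, C13, C14. C10 carries methyl C20 and the C1H2–C2O2H arm; C5 carries C4(Me)2–C3O2H; C13 carries methyl C17 and vinyl C15=C16. β = face of the C10 methyl, α = face of H9.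
- Assumption: the antipode of the oxazaborolidinium catalyst in step 1 is the one that gives (R)-3; if the (R)-prolinol-derived catalyst gives (S)-3, its mirror image is used.
- Compounds 15 and 17–20 are E/Z mixtures at the enol ether, 18 is an anomer mixture and 16 a C4-epimer mixture; all of these elements disappear later. The C14 carbinol configuration in 10, 11 and 14–20 is temporary.

Step 1
Reactants: 1 methacrolein (2-methylprop-2-enal); 2 buta-1,3-diene
Product: 3 (R)-1-methylcyclohex-3-ene-1-carbaldehyde
Conditions: 2 (excess), (R)-3,3-diphenyl-1-(2-methylphenyl)tetrahydropyrrolo[1,2-c][1,3,2]oxazaborole·HN(SO2CF3)2 (10 mol%), CH2Cl2, −78 °C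
Reagents that add atoms: none
Why: Catalytic enantioselective Diels–Alder reaction of an α-substituted acrolein with a simple diene under chiral oxazaborolidinium activation, in which the catalyst shields one face of the bound enal and so sets the quaternary centre C13.

Step 2
Reactants: 3 (R)-1-methylcyclohex-3-ene-1-carbaldehyde
Product: 4 (R)-1-methylcyclohex-3-ene-1-carboxylic acid
Conditions: NaClO2, NaH2PO4, 2-methyl-2-butene, t-BuOH/H2O, 0 °C → rt
Reagents that add atoms: sodium chlorite, [Na+].[O-]Cl=O
Why: Pinnick oxidation converts the non-enolisable aldehyde to the acid without touching the ring alkene, because the alkene scavenger takes up the hypochlorite.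

Step 3
Reactants: 4 (R)-1-methylcyclohex-3-ene-1-carboxylic acid
Product: 5 iodolactone (4-iodo-1-methyl-6-oxabicyclo[3.2.1]octan-7-one; O11 α, iodine on C9 β)
Conditions: I2, KI, NaHCO3, H2O/THF, 0 °C → rt, dark
Reagents that add atoms: iodine, II
Why: Iodolactonisation, in which the carboxylate can only reach C11 to form the cis-bridged γ-lactone and attacks anti to the iodonium ion, so O11 is set cis to C15 (both α) and iodine ends trans on C9.

Step 4
Reactants: 5 iodolactone
Product: 6 (1R,5R)-1-methyl-6-oxabicyclo[3.2.1]oct-3-en-7-one (C8=C9 alkene)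
Conditions: DBU, toluene, 110 °C
Reagents that add atoms: none
Why: E2 dehydroiodination, in which only a hydrogen on C8 is anti-periplanar to the axial C9–I bond (H11 is syn), so the double bond should form at C8=C9 only.

Step 5
Reactants: 6 alkene lactone
Product: 7 (1S,5R)-1-methyl-6-oxabicyclo[3.2.1]oct-3-ene-2,7-dione (C14 ketone conjugated with C8=C9)
Conditions: CrO3, 3,5-dimethylpyrazole, CH2Cl2, −20 °C
Reagents that add atoms: chromium trioxide, O=[Cr](=O)=O
Why: Allylic oxidation of a cyclohexene to the enone, in which C14 is the only allylic methylene and the bridgehead C11–H lies in the nodal plane of the π-bond, while the lactone is inert to the oxidant.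

Step 6
Reactants: 7 enone lactone
Product: 8 3-iodo-1-methyl-6-oxabicyclo[3.2.1]oct-3-ene-2,7-dione (iodine on C8)
Conditions: I2, pyridine/CH2Cl2 (1:1), 0 °C → rt
Reagents that add atoms: iodine, II
Why: Johnson α-iodination of an enone (pyridine conjugate addition at C9, iodination of the enolate at C8, loss of pyridine), for which the non-enolisable C14 ketone leaves no other site.

Step 7
Reactants: 8 α-iodoenone
Product: 9 3-ethenyl-1-methyl-6-oxabicyclo[3.2.1]oct-3-ene-2,7-dione (vinyl C7=C6 on C8)
Conditions: Bu3SnCH=CH2, Pd2(dba)3 (2.5 mol%), AsPh3 (10 mol%), CuI (10 mol%), NMP, rt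
Reagents that add atoms: tributyl(vinyl)stannane, C=C[Sn](CCCC)(CCCC)CCCC
Why: Stille coupling of an α-iodoenone with a vinylstannane under mild, neutral conditions that leave the lactone untouched; the cross-conjugated dienone is carried on directly.

Step 8
Reactants: 9 dienone
Product: 10 dienol (2-hydroxy-1-methyl-3-vinyl-6-oxabicyclo[3.2.1]oct-3-en-7-one; 14α-OH, on the side of the lactone bridge)
Conditions: NaBH4, CeCl3·7H2O, MeOH, −40 °C
Reagents that add atoms: none
Why: Luche 1,2-reduction of the enone, in which hydride should enter from the exo (β) face away from the lactone carbonyl to give the 14α-alcohol, while the lactone survives at low temperature.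

Step 9
Reactants: 10 dienol
Product: 11 triethylsilyl ether of 10 (ring-C diene: C9=C8–C7=C6, 14α-OSiEt3, 11α,15-lactone)
Conditions: Et3SiCl, imidazole, DMF, 0 °C → rt
Reagents that add atoms: chlorotriethylsilane, CC[Si](Cl)(CC)CC
Why: Standard silylation, which turns C14 into a plain alkyl-type substituent of the diene and keeps the α-face covered.

Step 10
Reactants: 1 methacrolein; 12 tert-butyl but-3-enoate
Product: 13 tert-butyl (E)-4-methyl-5-oxopent-3-enoate
Conditions: 1 (5 equiv), RuCl2(=CH-C6H4-2-O-i-Pr)(H2IMes) (second-generation Hoveyda–Grubbs catalyst, 3 mol%), CH2Cl2, 40 °C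
Reagents that add atoms: none
Why: Olefin cross-metathesis of a terminal alkene with methacrolein, which should give the trisubstituted enal as the E isomer, the conjugated and thermodynamically preferred one.

Step 11
Reactants: 11 ring-C diene; 13 tert-butyl (E)-4-methyl-5-oxopent-3-enoate
Product: 14 Diels–Alder adduct (ring B closed: Δ7; 9α-H; 10β-methyl; 10α-formyl; 5α-H; 5β-CH2CO2t-Bu; 14α-OSiEt3; 11α,15-lactone)
Conditions: 13 and Al(OC6H3-2,6-Ph2)3 (1.2 equiv), toluene, −78 °C, then 11, −78 → −20 °C
Reagents that add atoms: none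
Why: The step is a Lewis-acid-promoted intermolecular [4+2] cycloaddition of normal electron demand, concerted but asynchronous (the bond from the unsubstituted diene terminus C6 to the enal β-carbon C5 leads, C9–C10 follows), and its closest known type is the Lewis-acid Diels–Alder reaction of 1-vinylcyclohexenes with α-methyl-α,β-unsaturated aldehydes, including the exo-selective variant with bulky aluminium aryloxides. Ring B (C5–C6–C7–C8–C9–C10) is closed by suprafacial–suprafacial addition of the C10=C5 bond across C9 and C6, both σ-bonds forming in one operation and the C7=C8 double bond remaining. C9 is set by attack on the β-face, because the O11–C15 lactone bridge and the 14α-silyloxy group cover the α-face of the bicyclic diene. C10 and C5 are fixed relative to each other by the E-geometry of 13 (methyl and CH2CO2t-Bu cis) and relative to C9 by the exo position of the formyl group. The step needs regio-, facial and exo selectivity: joining the formyl-bearing carbon to the ring terminus C9 is the normal "ortho" outcome for 1-vinylcycloalkenes, and exo selectivity is expected because the formyl group bound to the bulky aluminium phenoxide does not fit the endo pocket over ring C (between H14β and the C12 bridge), so the small α-methyl group goes endo, as α-methyl enals prefer in any case. The aluminium reagent binds aldehydes selectively, so the allylic lactone and the silyl ether of the diene should not be ionised.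

Step 12
Reactants: 14 Diels–Alder adduct
Product: 15 methyl enol ether (C10–CH=CH–OMe in place of the formyl group)
Conditions: Ph3P(CH2OMe)Cl, KN(SiMe3)2, THF, 0 °C → rt
Reagents that add atoms: (methoxymethyl)triphenylphosphonium chloride, [Cl-].COC[P+](c1ccccc1)(c1ccccc1)c1ccccc1
Why: Wittig one-carbon homologation of the non-enolisable neopentyl aldehyde brings in C2 and masks it as an enol ether that tolerates the strong bases and the hydride of the next steps; lactone, silyl ether and tert-butyl ester do not react with the ylide.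

Step 13
Reactants: 15 methyl enol ether
Product: 17 gem-dimethyl ester (C5–CMe2–CO2t-Bu; C4 quaternary), via C4-monomethyl ester 16 (not isolated)
Conditions: LiN(i-Pr)2 (1.1 equiv), THF, −78 °C, MeI; then LiN(i-Pr)2 (1.3 equiv), DMPU, −78 °C, MeI, → 0 °C (one pot)
Reagents that add atoms: iodomethane, CI
Why: Two successive ester-enolate alkylations build the C4 quaternary carbon after the ring is closed, both C4 epimers of 16 converging on 17; the only acidic C–H bonds are those α to the tert-butyl ester, since the bridged lactone has no α-hydrogen.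

Step 14
Reactants: 17 gem-dimethyl ester
Product: 18 lactol (C15 hemiacetal bridging C13 and O11)
Conditions: i-Bu2AlH (1.2 equiv), CH2Cl2, −78 °C; aq. potassium sodium tartrate work-up
Reagents that add atoms: none
Why: Partial reduction of a lactone to the lactol at low temperature, chemoselective because the strained bridged lactone is far more electrophilic than the hindered, pivalate-like tert-butyl ester.

Step 15
Reactants: 18 lactol
Product: 19 13α-vinyl-11α-alcohol (lactone bridge opened)
Conditions: Ph3PCH3Br, KN(SiMe3)2, THF, 0 → 40 °C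
Reagents that add atoms: methyltriphenylphosphonium bromide, [Br-].C[P+](c1ccccc1)(c1ccccc1)c1ccccc1
Why: Wittig methylenation of the lactol through its hydroxy-aldehyde form turns the temporary bridge into the C13 vinyl group and the free 11α-hydroxyl; the aldehyde carbon has no α-hydrogen, so nothing can epimerise.

Step 16
Reactants: 19 13α-vinyl-11α-alcohol
Product: 20 11α-benzoate
Conditions: BzCl, pyridine, DMAP (cat.), CH2Cl2, 0 °C → rt
Reagents that add atoms: benzoyl chloride, O=C(Cl)c1ccccc1
Why: Acylation of the only free (equatorial, secondary) hydroxyl, done before C2 is unmasked so that no δ-lactone can form between O11 and C2.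

Step 17
Reactants: 20 11α-benzoate
Product: 22 enone acid (C2 carboxylic acid; 14-oxo-Δ7), via hydroxy aldehyde 21 (not isolated)
Conditions: CrO3, H2SO4, H2O, acetone, 0 °C (Jones oxidation)
Reagents that add atoms: water, O; chromium trioxide, O=[Cr](=O)=O
Why: Under Jones conditions the enol ether and the triethylsilyl ether are hydrolysed, the aldehyde is oxidised to the C2 acid and the allylic 14-alcohol to the enone in one operation; benzoate, vinyl group and tert-butyl ester should survive the short exposure at 0 °C.

Step 18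
Reactants: 22 enone acid
Product: 23 14β-allylic alcohol (equatorial OH)
Conditions: NaBH4, CeCl3·7H2O, MeOH, −20 °C
Reagents that add atoms: none
Why: Luche 1,2-reduction with axial hydride attack from the α-face, anti to the axial 13β-methyl group, should give the equatorial 14β-alcohol; benzoate and tert-butyl ester are not reduced and the acid is only deprotonated.

Step 19
Reactants: 23 14β-allylic alcohol
Product: 24 7β,8β-epoxy-14β-alcohol
Conditions: VO(acac)2 (5 mol%), t-BuOOH, CH2Cl2, 0 °C → rt
Reagents that add atoms: tert-butyl hydroperoxide, CC(C)(C)OO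
Why: Vanadium-catalysed hydroxyl-directed epoxidation delivers oxygen to the C7=C8 bond from the face of the 14β-hydroxyl, which sets the C8–O bond β against the steric bias of the C17 and C20 methyl groups and leaves the isolated vinyl group untouched.

Step 20
Reactants: 24 7β,8β-epoxy-14β-alcohol
Product: 25 7β,8β-epoxy-14-ketone
Conditions: Dess–Martin periodinane, CH2Cl2, 0 °C → rt
Reagents that add atoms: none
Why: Mild oxidation of the hindered secondary alcohol to the ketone, which also makes C8 an α-keto carbon that cannot be opened in the next step; epoxide, esters and acid are inert.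

Step 21
Reactants: 25 7β,8β-epoxy-14-ketone
Product: 26 mono-tert-butyl ester of the target (7α-OAc, 8β-OH, 14-ketone)
Conditions: AcOH, NaOAc, 70 °C
Reagents that add atoms: acetic acid, CC(=O)O
Why: Acetolysis of an α,β-epoxy ketone at the β-carbon: acetate attacks the secondary C7 from the open α-face with inversion (trans-diaxial, Fürst–Plattner), while the tertiary, carbonyl-flanked C8 keeps its β-oxygen; the resulting β-acetoxy ketone cannot eliminate because C8 has no hydrogen.

Step 22
Reactants: 26 mono-tert-butyl ester of the target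
Product: 27 target diacid
Conditions: CF3CO2H, CH2Cl2, 0 °C → rt
Reagents that add atoms: none
Why: Acidolysis of the tert-butyl ester by loss of isobutene; acetate, benzoate, the vinyl group and the tertiary α-ketol (whose ionisation is disfavoured next to the ketone) should be stable.

**Compound list**
1 | methacrolein (2-methylprop-2-enal) | C=C(C)C=O | starting material
2 | buta-1,3-diene | C=CC=C | starting material
3 | (R)-1-methylcyclohex-3-ene-1-carbaldehyde | O=C[C@@]1(C)CC=CCC1 | intermediate
4 | (R)-1-methylcyclohex-3-ene-1-carboxylic acid | OC(=O)[C@@]1(C)CC=CCC1 | intermediate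
5 | iodolactone, 4-iodo-1-methyl-6-oxabicyclo[3.2.1]octan-7-one (O11 α, I on C9 β) | O=C1O[C@@H]2C[C@@]1(C)CC[C@H]2I | intermediate
6 | (1R,5R)-1-methyl-6-oxabicyclo[3.2.1]oct-3-en-7-one | O=C1O[C@@H]2C[C@@]1(C)CC=C2 | intermediate
7 | (1S,5R)-1-methyl-6-oxabicyclo[3.2.1]oct-3-ene-2,7-dione | O=C1O[C@@H]2C[C@@]1(C)C(=O)C=C2 | intermediate
8 | 3-iodo derivative of 7 (iodine on C8) | O=C1O[C@@H]2C[C@@]1(C)C(=O)C(I)=C2 | intermediate
9 | 3-ethenyl derivative of 7 (cross-conjugated dienone) | O=C1O[C@@H]2C[C@@]1(C)C(=O)C(C=C)=C2 | intermediate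
10 | dienol, 14α-OH (2-hydroxy-1-methyl-3-vinyl-6-oxabicyclo[3.2.1]oct-3-en-7-one) | O=C1O[C@@H]2C[C@@]1(C)[C@H](O)C(C=C)=C2 | intermediate
11 | triethylsilyl ether of 10 (ring-C diene) | O=C1O[C@@H]2C[C@@]1(C)[C@H](O[Si](CC)(CC)CC)C(C=C)=C2 | intermediate
12 | tert-butyl but-3-enoate | C=CCC(=O)OC(C)(C)C | starting material
13 | tert-butyl (E)-4-methyl-5-oxopent-3-enoate | O=C/C(C)=C/CC(=O)OC(C)(C)C | intermediate
14 | Diels–Alder adduct (Δ7; 9α-H; 10β-Me; 10α-CHO; 5β-CH2CO2t-Bu; 14α-OSiEt3; 11α,15-lactone) | O=C1O[C@@H]2C[C@@]1(C)[C@H](O[Si](CC)(CC)CC)C3=CC[C@@H](CC(=O)OC(C)(C)C)[C@](C)(C=O)[C@@H]23 | intermediate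
15 | methyl enol ether of 14 (C10–CH=CH–OMe, E/Z mixture) | O=C1O[C@@H]2C[C@@]1(C)[C@H](O[Si](CC)(CC)CC)C3=CC[C@@H](CC(=O)OC(C)(C)C)[C@](C)(C=COC)[C@@H]23 | intermediate
16 | C4-monomethyl ester (C4 epimers; not isolated) | O=C1O[C@@H]2C[C@@]1(C)[C@H](O[Si](CC)(CC)CC)C3=CC[C@@H](C(C)C(=O)OC(C)(C)C)[C@](C)(C=COC)[C@@H]23 | intermediate
17 | C4-gem-dimethyl ester (C5–CMe2–CO2t-Bu) | O=C1O[C@@H]2C[C@@]1(C)[C@H](O[Si](CC)(CC)CC)C3=CC[C@@H](C(C)(C)C(=O)OC(C)(C)C)[C@](C)(C=COC)[C@@H]23 | intermediate
18 | lactol (C15 hemiacetal, anomer mixture) | OC1O[C@@H]2C[C@@]1(C)[C@H](O[Si](CC)(CC)CC)C3=CC[C@@H](C(C)(C)C(=O)OC(C)(C)C)[C@](C)(C=COC)[C@@H]23 | intermediate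
19 | 13α-vinyl-11α-alcohol (14α-OSiEt3, Δ7, enol ether, tert-butyl ester) | C=C[C@@]1(C)C[C@@H](O)[C@@H]2[C@@](C)(C=COC)[C@H](C(C)(C)C(=O)OC(C)(C)C)CC=C2[C@H]1O[Si](CC)(CC)CC | intermediate
20 | 11α-benzoate of 19 | C=C[C@@]1(C)C[C@@H](OC(=O)c3ccccc3)[C@@H]2[C@@](C)(C=COC)[C@H](C(C)(C)C(=O)OC(C)(C)C)CC=C2[C@H]1O[Si](CC)(CC)CC | intermediate
21 | 14α-hydroxy C2-aldehyde (not isolated) | C=C[C@@]1(C)C[C@@H](OC(=O)c3ccccc3)[C@@H]2[C@@](C)(CC=O)[C@H](C(C)(C)C(=O)OC(C)(C)C)CC=C2[C@H]1O | intermediate
22 | enone acid (C2-CO2H, 14-oxo-Δ7, 11α-OBz, C3 tert-butyl ester) | C=C[C@@]1(C)C[C@@H](OC(=O)c3ccccc3)[C@@H]2[C@@](C)(CC(=O)O)[C@H](C(C)(C)C(=O)OC(C)(C)C)CC=C2C1=O | intermediate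
23 | 14β-allylic alcohol | C=C[C@@]1(C)C[C@@H](OC(=O)c3ccccc3)[C@@H]2[C@@](C)(CC(=O)O)[C@H](C(C)(C)C(=O)OC(C)(C)C)CC=C2[C@@H]1O | intermediate
24 | 7β,8β-epoxy-14β-alcohol | C=C[C@@]1(C)C[C@@H](OC(=O)c4ccccc4)[C@@H]2[C@@](C)(CC(=O)O)[C@H](C(C)(C)C(=O)OC(C)(C)C)C[C@@H]3O[C@]23[C@@H]1O | intermediate
25 | 7β,8β-epoxy-14-ketone | C=C[C@@]1(C)C[C@@H](OC(=O)c4ccccc4)[C@@H]2[C@@](C)(CC(=O)O)[C@H](C(C)(C)C(=O)OC(C)(C)C)C[C@@H]3O[C@]23C1=O | intermediate
26 | mono-tert-butyl (C3) ester of the target | C=C[C@@]1(C)C[C@@H](OC(=O)c3ccccc3)[C@@H]2[C@@](C)(CC(=O)O)[C@H](C(C)(C)C(=O)OC(C)(C)C)C[C@@H](OC(C)=O)[C@@]2(O)C1=O | intermediate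
27 | target: 7α-acetoxy-11α-benzoyloxy-8β-hydroxy-14-oxo ring-B/C diacid | C=C[C@@]1(C)C[C@@H](OC(=O)c2ccccc2)[C@@H]2[C@@](C)(CC(=O)O)[C@H](C(C)(C)C(=O)O)C[C@@H](OC(C)=O)[C@@]2(O)C1=O | target

**Step count:** 22 steps in total. Longest linear sequence: 21 steps (steps 1–9 and 11–22).

**Three steps most likely to fail**

Step 11 (key cycloaddition). What may go wrong: the formyl group may take the endo position, which would invert C10 and C5 relative to C9. The hindered trisubstituted enal may also add so slowly that Lewis-acid ionisation of the allylic lactone takes over. Fallback, setting out from 11 and 13 and coming back at 14: 13 is converted with ethane-1,2-diol and catalytic p-toluenesulfonic acid into tert-butyl (E)-4-(1,3-dioxolan-2-yl)pent-3-enoate F1. With catalytic Me3SiOSO2CF3 and 2,6-di-tert-butylpyridine in CH2Cl2 at −78 °C, F1 opens to a 2-alkoxy-allyl cation, a much stronger and bulkier 2π partner (ionic Diels–Alder reaction of the Gassman type). This should add to 11 on the same β-face to give the dioxolane adduct F2. Pyridinium p-toluenesulfonate in wet acetone then returns aldehyde 14.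

Step 19 (directed epoxidation). What may go wrong: delivery to the β-face, which carries the two axial methyl groups C17 and C20, may be slow or unselective, or oxidation of the allylic alcohol back to 22 may win. Fallback, setting out from 23 and coming back at 24: N-bromosuccinimide in aqueous acetone forms the bromonium ion on the open α-face and water opens it at the tertiary C8 from the β-side (Markovnikov, trans-diaxial) to the 7α-bromo-8β,14β-diol F3. DBU then closes the 7β,8β-epoxide 24 by intramolecular SN2 displacement of bromide.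

Step 21 (acetolysis). What may go wrong: the opening in acetic acid may be sluggish, or an acid-induced acyl shift of the epoxy ketone (House-type rearrangement) may compete. Fallback, setting out from 24 and coming back at 26: the order of oxidation and opening is reversed. Ti(O-i-Pr)4 with AcOH in CH2Cl2 opens the 2,3-epoxy alcohol 24 at the carbon remote from the carbinol (C7, the known titanium-assisted C3-selective opening) with inversion, to the 7α-acetoxy-8β,14β-diol F4. Dess–Martin oxidation of the one remaining secondary hydroxyl (C14) then gives 26.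

**Further compounds**
F1 | step 11 | tert-butyl (E)-4-(1,3-dioxolan-2-yl)pent-3-enoate | O1CCOC1/C(C)=C/CC(=O)OC(C)(C)C
F2 | step 11 | dioxolane analogue of 14 (C10 carries 1,3-dioxolan-2-yl in place of formyl) | O=C1O[C@@H]2C[C@@]1(C)[C@H](O[Si](CC)(CC)CC)C3=CC[C@@H](CC(=O)OC(C)(C)C)[C@](C)(C4OCCO4)[C@@H]23
F3 | step 19 | 7α-bromo-8β,14β-diol | C=C[C@@]1(C)C[C@@H](OC(=O)c3ccccc3)[C@@H]2[C@@](C)(CC(=O)O)[C@H](C(C)(C)C(=O)OC(C)(C)C)C[C@@H](Br)[C@@]2(O)[C@@H]1O
F4 | step 21 | 7α-acetoxy-8β,14β-diol | C=C[C@@]1(C)C[C@@H](OC(=O)c3ccccc3)[C@@H]2[C@@](C)(CC(=O)O)[C@H](C(C)(C)C(=O)OC(C)(C)C)C[C@@H](OC(C)=O)[C@@]2(O)[C@@H]1O
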